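The leftover, the part of the L charged not read as G after 5.00 h, was 70.8% in ash and 80.7% in alder, whereas a rate first order in L at a fixed level of J in solution would leave equal fractions, so in these two runs the time needed per unit of G grows with the charge.

common to all: J 12 mM (held)

| charge | L | remark | time |
|---|---|---|---|
| ash | 0.17 M | run made earlier |  |
| alder | 0.38 M | run made earlier |  |
| flask | 0.25 M |  | 5.0 h |

- ash (time / h: G / %): 0.667: 2.9; 1.33: 8.6; 2.00: 12.0; 3.00: 19.2; 4.00: 24.5; 5.00: 29.2
- alder (time / h: G / %): 0.250: 1.3; 0.833: 4.9; 1.33: 4.1; 2.00: 9.1; 3.00: 13.7; 4.00: 15.8; 5.00: 19.3

(scatter of a reading: 1 percentage point)

- at the start none of J is in solution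

- delta: doubling the transfer coefficient of J, all else as stated
- alpha: doubling the saturation concentration of J, all else as stated

* amount of G at 5.0 h, in percent of the L charged
* the change that raises the amount of G at 5.0 h, in percent of the L charged most ("none" if none brings more than 2 percentage points) (delta / alpha / none)
* amount of G at 5.0 h, in percent of the L charged, after delta

J in solution is the reagent present in the smaller amount, since it starts at none and its saturation level is 12 mM against 0.17 M of L in ash, so we write its balance: transfer from the held gas feeds it, L consumes it, and with the two quasi-steady, reading time over fraction of G is a sum of two times. The reaction time is independent of [L], and the delivery time, in which the gas brings one J per L charged, is proportional to [L]. Ash reads 17.1 h and alder 25.9 h, each with the scatter of its readings, so a straight line through them, taken back to no charge, reads a reaction time of 10.0 h. For the flask the same line reads a delivery time of 10.5 h, about equal to the reaction time, so neither is a rate-limiting step. Their sum is 20.5 h, the turnover time.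

Our line gives 24.4% of G, and 32.8% after delta, which halves the delivery time. Alpha halves both times, so it gives the shorter turnover time. The forecast, integrating its rate law, prints 24.5%, 32.5% after delta, and alpha as the best change, reasoning “That points to mixed control: J is supplied by gas transfer and consumed by reaction”.

The flask gives 25.3%, and 34.9% after delta; the best change is alpha, worth 14 percentage points against 9.5 points for delta.

    L + D → G (k = 21.0 L mol⁻¹ h⁻¹)
    J ⇌ D, rate k2*(csat - [D]) (kL = 2.20 h⁻¹)
    L + 2 D → E (k = 1900 L² mol⁻² h⁻¹)

Its 25.3% makes a turnover time of 19.7 h against our 20.5 h. The neighbouring flask, with [L] at 1.0 M and the time held, we put on the same line: its delivery time is 41.8 h, longer than the reaction time of 10.0 h, its turnover time is 51.8 h, and so we reckon 9.65% of G. That flask holds 10.1% of G, with 89% of its L left.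

The data are simulated for substances that don't exist; scatter was added.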